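**Plan**

- Cuts, latest first: the C2=C3 enoate bond of the side chain (Still–Gennari olefination), then its C4–C5 bond (allylic bromide plus a two-carbon aldehyde-anion equivalent), then the C7–O bond of the phenol (back to a C7 boronate).
- Ring A (the benzene ring C4a, C5, C6, C7, C8, C8a; chroman numbering O1, C2, C3, C4) is fused to the pyran ring along C4a–C8a. It is cut at C4a–C8a, C5–C6 and C7–C8 into three alkynes: an O1-bound ethynyl ether (C8a, C8), a methyl-capped alkyne (C4a, C5) tied to O1 through C4–C3–C2, and an ethynylboronate (C6, C7) whose boron stands in for the C7 hydroxyl.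
- Forward: (R)-linalool is turned into the tethered 1,7-diyne (vinyl group to CH2CH2C≡CCH3, tertiary hydroxyl to OC≡CH). One ruthenium-catalysed [2+2+2] cycloaddition then closes the pyran ring and ring A together, and the prenyl terminus is afterwards grown into the dienoate chain.
- Stereochemistry: C2 (R) is the carbinol carbon of (R)-linalool and no bond to it is ever broken. The 6E alkene comes from E-selective allylic oxidation of the prenyl group and the 2Z enoate from the Still–Gennari reaction.

Key step: step 6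

Assumption: commercial (R)-(−)-linalool is taken to be of high enantiomeric purity, because the route passes its carbinol configuration on unchanged and offers no later point at which it is upgraded.

**Route**

Step 1
Reactants: 1 (R)-linalool [(3R)-3,7-dimethylocta-1,6-dien-3-ol]
Product: 3 (3R)-3,7-dimethyloct-6-ene-1,3-diol, via B-alkyl-9-BBN adduct 2 (not isolated)
Conditions: 9-BBN (2 equiv), THF, 0 °C to rt; then NaOH (aq), H2O2 (30% aq), 0 °C to rt
Reagents that add atoms: hydrogen peroxide, OO
Why: Brown hydroboration–oxidation, in which the bulky 9-BBN adds anti-Markovnikov to the monosubstituted vinyl group far faster than to the trisubstituted alkene and oxidation of the C–B bond gives the primary alcohol without touching the carbinol stereocentre.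

Step 2
Reactants: 3 (3R)-3,7-dimethyloct-6-ene-1,3-diol
Product: 5 (3R)-3,7-dimethyl-3-[(trimethylsilyl)oxy]oct-6-en-1-yl 4-methylbenzenesulfonate, via hydroxy tosylate 4 (not isolated)
Conditions: TsCl, Et3N, DMAP (cat.), CH2Cl2, 0 °C; then 1-(trimethylsilyl)imidazole, rt
Reagents that add atoms: 4-methylbenzenesulfonyl chloride (TsCl), Cc1ccc(cc1)S(=O)(=O)Cl; 1-(trimethylsilyl)imidazole, C[Si](C)(C)n1ccnc1
Why: Selective sulfonylation of the primary hydroxyl (the tertiary one is too hindered for TsCl) followed by silyl protection of the tertiary hydroxyl with a strong silyl donor, so that no alkoxide can close an oxetane onto the tosylate in step 3.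

Step 3
Reactants: 5 (3R)-3,7-dimethyl-3-[(trimethylsilyl)oxy]oct-6-en-1-yl 4-methylbenzenesulfonate; 6 1-propynyllithium
Product: 8 (6R)-2,6-dimethylundec-2-en-9-yn-6-ol, via silyl ether alkyne 7 (not isolated)
Conditions: 6 (2 equiv), THF/DMPU, 0 °C to rt; then MeOH, K2CO3, rt
Reagents that add atoms: none
Why: SN2 alkylation of a lithium acetylide by a primary tosylate in a dipolar aprotic medium builds the methyl-capped alkyne arm, and base-catalysed methanolysis of the trimethylsilyl ether in the same flask returns the tertiary alcohol.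

Step 4
Reactants: 8 (6R)-2,6-dimethylundec-2-en-9-yn-6-ol; 9 trichloroethylene
Product: 10 (6R)-6-{[(E)-1,2-dichloroethenyl]oxy}-2,6-dimethylundec-2-en-9-yne
Conditions: KH, THF, 0 °C to rt; then 9, −50 °C to rt
Reagents that add atoms: none
Why: Alkoxide addition to dichloroacetylene generated in the flask by dehydrochlorination of trichloroethylene (the dichloroenol ether entry to ynol ethers) proceeds by anti addition to give the E-1,2-dichlorovinyl ether, and because only the O–H bond of 8 is engaged the carbinol configuration is retained.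

Step 5
Reactants: 10 (6R)-6-{[(E)-1,2-dichloroethenyl]oxy}-2,6-dimethylundec-2-en-9-yne
Product: 13 (6R)-6-(ethynyloxy)-2,6-dimethylundec-2-en-9-yne, via chloroethynyl ether 11 (not isolated), via lithium alkoxyacetylide 12 (not isolated)
Conditions: n-BuLi (2.4 equiv), THF, −78 to −40 °C; then MeOH, −78 °C; cold work-up, solution kept below 0 °C and used at once
Reagents that add atoms: none
Why: Dehydrochlorination by the first equivalent of n-BuLi gives the chloroalkynyl ether, chlorine–lithium exchange by the second gives the lithium alkoxyacetylide and cold protonation frees the terminal ynol ether (base-induced elimination then halogen–metal exchange), the product being handled cold because tertiary-alkyl ethynyl ethers lose ketene by a retro-ene path on warming.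

Step 6
Reactants: 13 (6R)-6-(ethynyloxy)-2,6-dimethylundec-2-en-9-yne; 14 2-ethynyl-4,4,5,5-tetramethyl-1,3,2-dioxaborolane
Product: 15 2-[(2R)-2,5-dimethyl-2-(4-methylpent-3-en-1-yl)-3,4-dihydro-2H-chromen-7-yl]-4,4,5,5-tetramethyl-1,3,2-dioxaborolane
Conditions: Cp*RuCl(cod) (10 mol %), 14 (3 equiv), ClCH2CH2Cl, rt, 13 added slowly
Reagents that add atoms: none
Why: Proposed new method: after loss of cod, divalent ruthenium binds both alkynes of 13 and couples them oxidatively to a tetravalent ruthenacycle (new C4a–C8a bond), the alkynylboronate 14 then inserts at the unsubstituted C8 terminus (new C7–C8 bond) and C–C reductive elimination makes C5–C6, releasing the arene and divalent ruthenium. The closest known reaction type is the Cp*RuCl(cod)-catalysed [2+2+2] cycloaddition of tethered diynes with alkynylboronates, together with related cyclotrimerisations of ynamide and alkynyl ether diynes; a tertiary-alkyl ethynyl ether as a diyne terminus has not been shown. The pyran ring closes in the oxidative coupling, the four-atom tether O1–C2–C3–C4 holding the two alkynes as a 1,7-diyne so that a six-membered ring fused to the metallacycle results, and ring A closes by intermolecular insertion of the third alkyne followed by reductive elimination. No stereocentre is created and no bond to C2 is made or broken, so the R configuration from linalool passes through unchanged. The step needs boron at C7 and not C6, which the unlike diyne termini should secure because the boron-bearing carbon of 14 bonds to the hydrogen-bearing C8 and the Bpin group thereby ends up meta to the C5 methyl instead of beside it. Slow addition of 13 to an excess of 14 holds back diyne self-coupling, and ambient temperature keeps the ynol ether from losing ketene by a retro-ene path.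

Step 7
Reactants: 15 2-[(2R)-2,5-dimethyl-2-(4-methylpent-3-en-1-yl)-3,4-dihydro-2H-chromen-7-yl]-4,4,5,5-tetramethyl-1,3,2-dioxaborolane
Product: 16 (2R)-2,5-dimethyl-2-(4-methylpent-3-en-1-yl)-3,4-dihydro-2H-chromen-7-ol
Conditions: H2O2 (30% aq), NaOH (aq), THF, 0 °C
Reagents that add atoms: hydrogen peroxide, OO
Why: Oxidation of an arylboronate by hydroperoxide anion, in which the boronate complex undergoes a 1,2-shift of the aryl group from boron to oxygen at the ipso carbon and hydrolysis gives the phenol, while the isolated trisubstituted alkene is inert to alkaline peroxide.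

Step 8
Reactants: 16 (2R)-2,5-dimethyl-2-(4-methylpent-3-en-1-yl)-3,4-dihydro-2H-chromen-7-ol
Product: 17 tert-butyl{[(2R)-2,5-dimethyl-2-(4-methylpent-3-en-1-yl)-3,4-dihydro-2H-chromen-7-yl]oxy}dimethylsilane
Conditions: TBSCl, imidazole, DMF, rt
Reagents that add atoms: tert-butyldimethylsilyl chloride (TBSCl), CC(C)(C)[Si](C)(C)Cl
Why: Imidazole-promoted silylation of a phenol (silyl ether protection) masks the acidic and oxidation-prone hydroxyl for the allylic oxidation and the carbanion steps that follow.

Step 9
Reactants: 17 tert-butyl{[(2R)-2,5-dimethyl-2-(4-methylpent-3-en-1-yl)-3,4-dihydro-2H-chromen-7-yl]oxy}dimethylsilane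
Product: 18 (2E)-5-[(2R)-7-{[tert-butyl(dimethyl)silyl]oxy}-2,5-dimethyl-3,4-dihydro-2H-chromen-2-yl]-2-methylpent-2-en-1-ol
Conditions: SeO2 (cat.), t-BuOOH, salicylic acid (cat.), CH2Cl2, 0 °C to rt
Reagents that add atoms: selenium dioxide, O=[Se]=O (oxygen donor, turned over by the hydroperoxide); tert-butyl hydroperoxide, CC(C)(C)OO
Why: Catalytic SeO2/t-BuOOH allylic oxidation (ene reaction followed by [2,3]-sigmatropic shift) attacks the more substituted end of the trisubstituted alkene and selects the E methyl of the gem-dimethyl terminus, which fixes the E geometry of the future C6=C7 alkene.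

Step 10
Reactants: 18 (2E)-5-[(2R)-7-{[tert-butyl(dimethyl)silyl]oxy}-2,5-dimethyl-3,4-dihydro-2H-chromen-2-yl]-2-methylpent-2-en-1-ol
Product: 19 {[(2R)-2-[(3E)-5-bromo-4-methylpent-3-en-1-yl]-2,5-dimethyl-3,4-dihydro-2H-chromen-7-yl]oxy}(tert-butyl)dimethylsilane
Conditions: CBr4, PPh3, CH2Cl2, 0 °C
Reagents that add atoms: tetrabromomethane, BrC(Br)(Br)Br
Why: Appel bromination converts the primary allylic alcohol into the bromide by SN2 displacement of the oxyphosphonium group under near-neutral conditions that leave the aryl silyl ether and the E alkene untouched.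

Step 11
Reactants: 19 {[(2R)-2-[(3E)-5-bromo-4-methylpent-3-en-1-yl]-2,5-dimethyl-3,4-dihydro-2H-chromen-7-yl]oxy}(tert-butyl)dimethylsilane; 20 N-tert-butylethanimine (acetaldehyde N-tert-butylimine)
Product: 22 (4E)-7-[(2R)-7-{[tert-butyl(dimethyl)silyl]oxy}-2,5-dimethyl-3,4-dihydro-2H-chromen-2-yl]-4-methylhept-4-enal, via N-tert-butyl imine 21 (not isolated)
Conditions: LiN(i-Pr)2, 20, THF, −78 to 0 °C; then 19, −78 to 0 °C; then oxalic acid (aq), rt
Reagents that add atoms: water, O
Why: Alkylation of a metalated aldimine (azaenolate alkylation) by the primary allylic bromide in SN2 fashion adds the two carbons C3 and C4 of the chain, and mild acid hydrolysis of the imine unveils the aldehyde without cleaving the aryl silyl ether.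

Step 12
Reactants: 22 (4E)-7-[(2R)-7-{[tert-butyl(dimethyl)silyl]oxy}-2,5-dimethyl-3,4-dihydro-2H-chromen-2-yl]-4-methylhept-4-enal; 23 methyl 2-[bis(2,2,2-trifluoroethoxy)phosphoryl]propanoate
Product: 24 methyl (2Z,6E)-9-[(2R)-7-{[tert-butyl(dimethyl)silyl]oxy}-2,5-dimethyl-3,4-dihydro-2H-chromen-2-yl]-2,6-dimethylnona-2,6-dienoate
Conditions: 23, KN(SiMe3)2, 18-crown-6, THF, −78 °C; then 22
Reagents that add atoms: none
Why: Still–Gennari variant of the Horner–Wadsworth–Emmons olefination, in which the electron-poor bis(trifluoroethyl) phosphonate under dissociating conditions eliminates rapidly from the kinetically formed adduct and so delivers the Z trisubstituted enoate.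

Step 13
Reactants: 24 methyl (2Z,6E)-9-[(2R)-7-{[tert-butyl(dimethyl)silyl]oxy}-2,5-dimethyl-3,4-dihydro-2H-chromen-2-yl]-2,6-dimethylnona-2,6-dienoate
Product: 25 methyl (2Z,6E)-9-[(2R)-7-hydroxy-2,5-dimethyl-3,4-dihydro-2H-chromen-2-yl]-2,6-dimethylnona-2,6-dienoate (CNP0319148.1)
Conditions: TBAF, AcOH, THF, 0 °C
Reagents that add atoms: none
Why: Fluoride-mediated desilylation of the aryl silyl ether, driven by the strong Si–F bond, with acetic acid buffering so that the phenoxide neither hydrolyses the methyl ester nor isomerises the Z enoate.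

**Compound list**

1 | (R)-linalool, (3R)-3,7-dimethylocta-1,6-dien-3-ol | CC(C)=CCC[C@@](C)(O)C=C | starting material
2 | (3S)-1-(9-borabicyclo[3.3.1]nonan-9-yl)-3,7-dimethyloct-6-en-3-ol (same spatial arrangement as 1; the descriptor changes only through CIP priority of the boron-bearing arm) | CC(C)=CCC[C@@](C)(O)CCB1C2CCCC1CCC2 | intermediate
3 | (3R)-3,7-dimethyloct-6-ene-1,3-diol | CC(C)=CCC[C@@](C)(O)CCO | intermediate
4 | (3R)-3-hydroxy-3,7-dimethyloct-6-en-1-yl 4-methylbenzenesulfonate | CC(C)=CCC[C@@](C)(O)CCOS(=O)(=O)c1ccc(C)cc1 | intermediate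
5 | (3R)-3,7-dimethyl-3-[(trimethylsilyl)oxy]oct-6-en-1-yl 4-methylbenzenesulfonate | CC(C)=CCC[C@@](C)(O[Si](C)(C)C)CCOS(=O)(=O)c1ccc(C)cc1 | intermediate
6 | 1-propynyllithium | [Li]C#CC | starting material
7 | {[(6R)-2,6-dimethylundec-2-en-9-yn-6-yl]oxy}trimethylsilane | CC(C)=CCC[C@@](C)(O[Si](C)(C)C)CCC#CC | intermediate
8 | (6R)-2,6-dimethylundec-2-en-9-yn-6-ol | CC(C)=CCC[C@@](C)(O)CCC#CC | intermediate
9 | trichloroethylene | ClC=C(Cl)Cl | starting material
10 | (6R)-6-{[(E)-1,2-dichloroethenyl]oxy}-2,6-dimethylundec-2-en-9-yne | CC(C)=CCC[C@@](C)(O/C(Cl)=C\Cl)CCC#CC | intermediate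
11 | (6R)-6-[(chloroethynyl)oxy]-2,6-dimethylundec-2-en-9-yne | CC(C)=CCC[C@@](C)(OC#CCl)CCC#CC | intermediate
12 | ({[(6R)-2,6-dimethylundec-2-en-9-yn-6-yl]oxy}ethynyl)lithium | CC(C)=CCC[C@@](C)(OC#C[Li])CCC#CC | intermediate
13 | (6R)-6-(ethynyloxy)-2,6-dimethylundec-2-en-9-yne (numbered from the alkyne end: (6R)-6-(ethynyloxy)-6,10-dimethylundec-9-en-2-yne) | CC(C)=CCC[C@@](C)(OC#C)CCC#CC | intermediate
14 | 2-ethynyl-4,4,5,5-tetramethyl-1,3,2-dioxaborolane | C#CB1OC(C)(C)C(C)(C)O1 | starting material
15 | 2-[(2R)-2,5-dimethyl-2-(4-methylpent-3-en-1-yl)-3,4-dihydro-2H-chromen-7-yl]-4,4,5,5-tetramethyl-1,3,2-dioxaborolane | CC(C)=CCC[C@]1(C)CCc2c(C)cc(B3OC(C)(C)C(C)(C)O3)cc2O1 | intermediate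
16 | (2R)-2,5-dimethyl-2-(4-methylpent-3-en-1-yl)-3,4-dihydro-2H-chromen-7-ol | CC(C)=CCC[C@]1(C)CCc2c(C)cc(O)cc2O1 | intermediate
17 | tert-butyl{[(2R)-2,5-dimethyl-2-(4-methylpent-3-en-1-yl)-3,4-dihydro-2H-chromen-7-yl]oxy}dimethylsilane | CC(C)=CCC[C@]1(C)CCc2c(C)cc(O[Si](C)(C)C(C)(C)C)cc2O1 | intermediate
18 | (2E)-5-[(2R)-7-{[tert-butyl(dimethyl)silyl]oxy}-2,5-dimethyl-3,4-dihydro-2H-chromen-2-yl]-2-methylpent-2-en-1-ol | OC/C(C)=C/CC[C@]1(C)CCc2c(C)cc(O[Si](C)(C)C(C)(C)C)cc2O1 | intermediate
19 | {[(2R)-2-[(3E)-5-bromo-4-methylpent-3-en-1-yl]-2,5-dimethyl-3,4-dihydro-2H-chromen-7-yl]oxy}(tert-butyl)dimethylsilane | BrC/C(C)=C/CC[C@]1(C)CCc2c(C)cc(O[Si](C)(C)C(C)(C)C)cc2O1 | intermediate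
20 | N-tert-butylethanimine (acetaldehyde N-tert-butylimine) | CC=NC(C)(C)C | starting material
21 | (4E)-N-tert-butyl-7-[(2R)-7-{[tert-butyl(dimethyl)silyl]oxy}-2,5-dimethyl-3,4-dihydro-2H-chromen-2-yl]-4-methylhept-4-en-1-imine | CC(C)(C)N=CCC/C(C)=C/CC[C@]1(C)CCc2c(C)cc(O[Si](C)(C)C(C)(C)C)cc2O1 | intermediate
22 | (4E)-7-[(2R)-7-{[tert-butyl(dimethyl)silyl]oxy}-2,5-dimethyl-3,4-dihydro-2H-chromen-2-yl]-4-methylhept-4-enal | O=CCC/C(C)=C/CC[C@]1(C)CCc2c(C)cc(O[Si](C)(C)C(C)(C)C)cc2O1 | intermediate
23 | methyl 2-[bis(2,2,2-trifluoroethoxy)phosphoryl]propanoate | COC(=O)C(C)P(=O)(OCC(F)(F)F)OCC(F)(F)F | starting material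
24 | methyl (2Z,6E)-9-[(2R)-7-{[tert-butyl(dimethyl)silyl]oxy}-2,5-dimethyl-3,4-dihydro-2H-chromen-2-yl]-2,6-dimethylnona-2,6-dienoate | COC(=O)/C(C)=C\CC/C(C)=C/CC[C@]1(C)CCc2c(C)cc(O[Si](C)(C)C(C)(C)C)cc2O1 | intermediate
25 | methyl (2Z,6E)-9-[(2R)-7-hydroxy-2,5-dimethyl-3,4-dihydro-2H-chromen-2-yl]-2,6-dimethylnona-2,6-dienoate | COC(=O)/C(C)=C\CC/C(C)=C/CC[C@]1(C)CCc2c(C)cc(O)cc2O1 | target

**Count**

Total steps: 13. Longest linear sequence: 13 steps, from 1 to 25; compounds 6, 9, 14, 20 and 23 are bought.

**Steps most likely to fail**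

1. Step 6 (proposed new method). The ynol ether terminus may fragment by retro-ene loss of ketene or be drawn into unproductive metal–alkyne chemistry before the oxidative coupling, and the boronate may insert with the opposite orientation. The fallback uses known chemistry and makes the aryl–O1 bond last instead of building ring A. It sets out from the borane 2, made from 1 as in step 1 with the oxidation left out. Commercial 3-bromo-5-methylphenol is iodinated para to the hydroxyl (N-iodosuccinimide, TsOH cat., MeCN) to 3-bromo-4-iodo-5-methylphenol F1 and silylated (TBSCl, imidazole, DMF) to tert-butyl(3-bromo-4-iodo-5-methylphenoxy)dimethylsilane F2. B-alkyl Suzuki–Miyaura coupling of 2 with F2 at the more reactive C–I bond (PdCl2(dppf), K3PO4, THF/DMF/H2O, rt to 50 °C) should give (3R)-1-(2-bromo-4-{[tert-butyl(dimethyl)silyl]oxy}-6-methylphenyl)-3,7-dimethyloct-6-en-3-ol F3. Buchwald–Hartwig-type intramolecular C–O coupling of the tertiary alcohol with the aryl bromide (Pd(OAc)2, 2-(di-tert-butylphosphino)-1,1'-binaphthyl, Cs2CO3, toluene, 80 °C) then closes the pyran ring: zerovalent palladium inserts into the C–Br bond, the alkoxide replaces bromide on the metal and C–O reductive elimination follows. This gives the silyl ether 17, where the route is rejoined before step 9.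

2. Step 4. The hindered tertiary potassium alkoxide may add only slowly to dichloroacetylene, so that decomposition of that reagent outruns formation of the enol ether. The fallback reaches the same ynol ether through a dibromoenol ether. It sets out from 8, which is formylated (acetic formic anhydride, pyridine, 0 °C) to (6R)-2,6-dimethylundec-2-en-9-yn-6-yl formate F4. Ramirez-type dibromomethylenation of the formate carbonyl (CBr4, PPh3, CH2Cl2, 0 °C to rt) gives (6R)-6-[(2,2-dibromoethenyl)oxy]-2,6-dimethylundec-2-en-9-yne F5. n-BuLi (2.2 equiv, THF, −78 °C) eliminates HBr to (6R)-6-[(bromoethynyl)oxy]-2,6-dimethylundec-2-en-9-yne F6, which undergoes bromine–lithium exchange to the lithium alkoxyacetylide 12. Cold quenching with MeOH gives 13, where the route is rejoined before step 6.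

3. Step 9. Conversion may stall while over-oxidation to the enal and attack at the benzylic C4 position or the electron-rich ring set in. The fallback installs the oxygenated E terminus by olefin metathesis instead of C–H oxidation. It sets out from 17, which undergoes cross-metathesis with methacrolein (second-generation Grubbs catalyst, CH2Cl2, 40 °C) with loss of 2-methylpropene to give (2E)-5-[(2R)-7-{[tert-butyl(dimethyl)silyl]oxy}-2,5-dimethyl-3,4-dihydro-2H-chromen-2-yl]-2-methylpent-2-enal F7, the E isomer being the thermodynamically favoured trisubstituted enal. Luche reduction (NaBH4, CeCl3·7H2O, MeOH, 0 °C) gives the allylic alcohol 18, where the route is rejoined before step 10.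

**Further compounds**

F1 | step 6 | 3-bromo-4-iodo-5-methylphenol | Cc1cc(O)cc(Br)c1I
F2 | step 6 | tert-butyl(3-bromo-4-iodo-5-methylphenoxy)dimethylsilane | Cc1cc(O[Si](C)(C)C(C)(C)C)cc(Br)c1I
F3 | step 6 | (3R)-1-(2-bromo-4-{[tert-butyl(dimethyl)silyl]oxy}-6-methylphenyl)-3,7-dimethyloct-6-en-3-ol | CC(C)=CCC[C@@](C)(O)CCc1c(C)cc(O[Si](C)(C)C(C)(C)C)cc1Br
F4 | step 4 | (6R)-2,6-dimethylundec-2-en-9-yn-6-yl formate | CC(C)=CCC[C@@](C)(OC=O)CCC#CC
F5 | step 4 | (6R)-6-[(2,2-dibromoethenyl)oxy]-2,6-dimethylundec-2-en-9-yne | CC(C)=CCC[C@@](C)(OC=C(Br)Br)CCC#CC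
F6 | step 4 | (6R)-6-[(bromoethynyl)oxy]-2,6-dimethylundec-2-en-9-yne | CC(C)=CCC[C@@](C)(OC#CBr)CCC#CC
F7 | step 9 | (2E)-5-[(2R)-7-{[tert-butyl(dimethyl)silyl]oxy}-2,5-dimethyl-3,4-dihydro-2H-chromen-2-yl]-2-methylpent-2-enal | O=C/C(C)=C/CC[C@]1(C)CCc2c(C)cc(O[Si](C)(C)C(C)(C)C)cc2O1
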